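## Analysis of the target

Compound 17 is a monocyclic oxolane. C2 carries the 3,4,5-trimethoxyphenyl group (ring B), C3 a hydroxymethyl group, C4 a benzyl group whose arene is 2,4,5-trimethoxyphenyl (ring A), and C5 is a plain CH2 next to O1. The three stereocentres are contiguous and are (2R,3R,4R); the three ring hydrogens lie on one face, so aryl, hydroxymethyl and benzyl are all cis. This all-cis array is the most crowded of the four diastereomers, so it has to be made under kinetic control, and no later step may equilibrate C2 or C3. The sensitive points are the benzylic C2–O1 bond (ionisation under acid, hydrogenolysis), the very electron-rich ring A (oxidation, electrophilic attack) and, in any intermediate with a carbonyl on C3, an acidic C3–H that sits β to the ring oxygen (epimerisation, ring opening by elimination). Apart from the one primary alcohol there is no functional handle, so the difficulty lies wholly in closing the ring with three adjacent centres in the less stable relationship and in one absolute sense. The strategy rests on the C2–C3 bond: it joins a benzylic ether carbon (ArCH–O) to a carbon bearing a one-carbon branch that can stand at the carboxyl level, which is what a donor/acceptor carbene leaves behind when it inserts into an ArCH2–O C–H bond. The C4 benzyl group fits the same picture: as a benzylidene it is the vinyl donor of that carbene, it leaves the carbene without a β-hydrogen, and it can become the C4 stereocentre afterwards by hydrogenation from the face left open by the cis substituents on C2 and C3.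

## Retrosynthetic reasoning

Target 17 is first taken back to the all-cis methyl ester 16. Only the oxidation level of the C3 branch changes. The ester is wanted because a carbonyl group on C3 is the acceptor that a stabilised carbene needs; the forward step is a hydride reduction that must be faster than enolisation at C3.

In 16 the C4–H bond and the benzylic C–H bond of the side chain are removed together, which gives the benzylidene oxolane 15. This takes the third stereocentre out of the ring-forming step: only C2 and C3 have to be created there, and C4 is relayed from them, since the cis aryl and ester groups of 15 cover one face of the exocyclic alkene. The forward reaction must add hydrogen syn from the open face without cleaving the allylic C5–O or the benzylic C2–O bond.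

The C2–C3 bond of 15 is cut next, which leads through the rhodium carbene 14 to the acyclic vinyl diazo ester 13. This is the only ring bond whose formation makes two stereocentres at once from an achiral open-chain precursor in which C2 is still an ordinary benzyl ether CH2. Cutting C3–C4 or a C–O bond would need a stereocentre made beforehand. The forward reaction has to choose the benzylic C–H bond five atoms from the carbene carbon, give the cis product, and do so in one absolute sense under the control of a chiral dirhodium carboxylate.

The diazo group of 13 is removed to give the β,γ-unsaturated ester 12. Its CH2 is activated by the ester and by the styrene unit, so diazo transfer is the natural forward step; it must not disturb the alkene geometry.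

In 12 the bond between the alkene carbon and the CH2CO2Me arm is cut, giving the alkenyl iodide 9 and methyl bromoacetate 10, which is used as its zinc enolate 11. A cross-coupling at an sp2 carbon goes with retention, so the geometry of the trisubstituted alkene (ring A cis to the CH2O arm, trans to the acetate arm) can be fixed earlier, in the iodide. That geometry matters in the key step because it keeps ring A away from the carbene carbon.

The ether C–O bond of 9 is cut to the iodo allylic alcohol 6 and the benzylic chloride 7. The ether is made after the alkene and not before, for two reasons: a free hydroxyl group is then available to steer the metal in the preceding step, and an alkoxide next to a carbon–metal bond is far less prone to β-elimination than an ether.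

In 6 the C–I and the vinylic C–H bond are removed, which gives the aryl propargylic alcohol 3. The forward step is a syn hydrometalation through alkoxide 4 and alkenylzirconocene 5, with the metal on the carbon next to the CH2O group, followed by iodinolysis with retention. Syn addition puts H and I cis, and so puts ring A cis to the CH2O group.

Alcohol 3 is cut at the aryl–alkyne bond into the aryl iodide 1 and prop-2-yn-1-ol 2, a routine sp2–sp coupling.

## Alternatives that were turned down

Alternative 1: The oxolane is cut at C2–C3 and C4–C5 at once. In the forward sense 2-(3,4,5-trimethoxyphenyl)furan A1 and maleic anhydride A2 would combine in a Diels–Alder reaction to the exo 7-oxanorbornene anhydride A3, whose oxygen bridge and four flanking carbons are the oxolane. The two-carbon alkene bridge would then be excised (oxidative cleavage and removal of both carbons), and the anhydride carbonyls turned into the C3 hydroxymethyl and the C4 benzyl group.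
- For it: cheap materials, a thermal cycloaddition with no chemoselectivity question, and an adduct that already holds the two carboxyl carbons cis to each other and cis to the aryl group.
- Against it: cycloadditions of furans with A2 are reversible, and A1 gives up aryl conjugation, so conversion to A3 is not assured.
- Against it: the bridgehead carbon of A3 that becomes C2 is quaternary. Removing its bridge carbon passes through a benzylic, oxygen-stabilised radical or cation.
- Against it: the two anhydride carbonyls differ only in their distance from the aryl group and still have to be told apart, and A3 is formed as a racemate.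
- Comparison: two C–C bonds are made only to be cut again, so the step count is well above that of the chosen route. The ring-forming step itself is more robust than a carbene insertion, and on that point the alternative is stronger. The chosen strategy offers in its place C2 and C3 created with their hydrogens already present, under catalyst control, and nothing to excise.

Alternative 2: The ring is cut at O1–C5 after C3 and C4 have been merged into an alkene. The vinyl oxirane A4 would rearrange under a Lewis-acidic copper catalyst: its allylic C–O bond breaks and the oxygen recloses on the alkene terminus, which forms O1–C5 and gives the 2,5-dihydrofuran A5. The aryl-bearing oxirane carbon becomes C2 untouched. Syn hydrogenation of the tetrasubstituted C3=C4 bond from the face opposite the C2 aryl group would then set C3 and C4 together, and desilylation would finish.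
- For it: the absolute configuration comes from an asymmetric epoxidation of an allylic alcohol, a dependable source, and the ring expansion does not touch it. The all-cis triad follows from one syn addition of hydrogen, and no diazo compound is needed.
- Against it: A4 needs a cross-conjugated dienol with a defined trisubstituted alkene, so the geometry problem of the chosen route returns, joined by the need to epoxidise one alkene of a diene.
- Against it: under the copper catalyst the oxirane can also open at its benzylic C–O bond, helped by the para-methoxy group of ring B, which leads to carbonyl rearrangement or loss of configuration at the future C2.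
- Against it: the hydrogenation must reduce an unactivated tetrasubstituted alkene whose C2–O bond is both benzylic and allylic, which invites hydrogenolysis.
- Comparison: the step count is about equal or slightly higher. On the source of absolute configuration this alternative is stronger, since the enantioselectivity of the chosen route rests on analogy. The chosen strategy offers in its place a hydrogenation of a trisubstituted styrene under mild conditions and a precursor reached by five routine steps.

Alternative 3: The ring is cut at O1–C2 and at the C3–carboxyl bond. The alkynol A6 would cyclise by 5-endo-dig attack of its hydroxyl group on the alkyne bound to divalent palladium, and the alkenylpalladium would be intercepted by methoxycarbonylation, giving the 4,5-dihydrofuran ester A7. Hydrogenation of its C2=C3 bond from the face opposite the C4 benzyl group would give the same all-cis ester 16, which is then reduced.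
- For it: the single stereocentre of A6 can be set by an auxiliary-controlled alkylation, A6 is assembled convergently, A7 has no epimerisable centre, and the route meets the chosen one at 16.
- Against it: the alkene of A7 is tetrasubstituted, a vinylogous carbonate, and conjugated with ring B, which makes it one of the least reactive alkenes toward hydrogenation. Forcing conditions threaten the benzylic C2–O bond of the product as it forms, and facial control rests on one substituent at C4.
- Against it: the oxidative carbonylation needs a stoichiometric oxidant to return palladium to the divalent state, in the presence of the easily oxidised ring A.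
- Comparison: with attachment and removal of the auxiliary the step count is comparable. The alternative is stronger in that its first stereocentre is set stoichiometrically and predictably, and its key product is robust. The chosen strategy offers in its place C2 and C3 formed in the ring-closing event under catalytic control, and a last stereocentre from an easy hydrogenation.

Key step: step 6

Assumption: the absolute sense of induction of Rh2(S-PTTL)4 in step 6 is assigned by analogy with insertions of aryl diazoacetates. If it proves to favour the (2S,3R) ester, the enantiomeric catalyst Rh2(R-PTTL)4 is used with no other change.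

## Route

Step 1
Reactants: 1 1-iodo-2,4,5-trimethoxybenzene; 2 prop-2-yn-1-ol
Product: 3 3-(2,4,5-trimethoxyphenyl)prop-2-yn-1-ol
Conditions: Pd(PPh3)2Cl2 (2 mol%), CuI (4 mol%), Et3N, THF, 50 °C
Reagents that add atoms: none
Why: Sonogashira coupling; oxidative addition of the aryl iodide to zerovalent palladium is fast even for this electron-rich ring, and the copper acetylide of 2 transmetalates without protection of the hydroxyl group.

Step 2
Reactants: 3 3-(2,4,5-trimethoxyphenyl)prop-2-yn-1-ol
Product: 6 (E)-2-iodo-3-(2,4,5-trimethoxyphenyl)prop-2-en-1-ol, via lithium alkoxide 4 (not isolated), via alkenylzirconocene 5 (not isolated)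
Conditions: n-BuLi, THF, −78 °C; Cp2Zr(H)Cl, ZnCl2 (cat.), rt; I2, 0 °C
Reagents that add atoms: iodine, II
Why: Alkoxide-directed hydrozirconation followed by iodinolysis: the Zr–H bond adds syn across the alkyne and the zirconium should settle on the carbon next to the alkoxide, where the oxygen holds it and where it is away from the ortho-substituted ring A, so hydrogen goes to the aryl-bearing carbon. Iodine cleaves the C–Zr bond with retention, which leaves H and I cis and ring A cis to the CH2O group; because an alkoxide is a poor leaving group, β-elimination to an allene is not expected.

Step 3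
Reactants: 6 (E)-2-iodo-3-(2,4,5-trimethoxyphenyl)prop-2-en-1-ol; 7 5-(chloromethyl)-1,2,3-trimethoxybenzene
Product: 9 (E)-1-[2-iodo-3-(3,4,5-trimethoxybenzyloxy)prop-1-enyl]-2,4,5-trimethoxybenzene, via sodium alkoxide 8 (not isolated)
Conditions: NaH, THF, 0 °C; then 7, n-Bu4NI (cat.), rt
Reagents that add atoms: none
Why: Williamson ether synthesis; the primary alkoxide 8 displaces chloride from the benzylic chloride 7 under iodide catalysis. The alkenyl iodide should survive the base because its vinylic hydrogen is cis to iodine, so anti elimination to the alkyne is not possible.

Step 4
Reactants: 9 (E)-1-[2-iodo-3-(3,4,5-trimethoxybenzyloxy)prop-1-enyl]-2,4,5-trimethoxybenzene; 10 methyl bromoacetate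
Product: 12 methyl (3Z)-3-[(3,4,5-trimethoxybenzyloxy)methyl]-4-(2,4,5-trimethoxyphenyl)but-3-enoate, via Reformatsky reagent 11 (not isolated)
Conditions: 10, Zn dust, TMSCl (cat.), THF, 40 °C; then 9, Pd(PPh3)4 (5 mol%), THF/DMPU, 50 °C
Reagents that add atoms: none
Why: Negishi-type cross-coupling of a Reformatsky reagent with an alkenyl iodide; oxidative addition to zerovalent palladium, transmetalation of the zinc enolate and reductive elimination all go with retention at the alkene carbon, so ring A stays cis to the CH2O arm (the descriptor changes from E to Z only through the priority rules). The double bond should stay in the β,γ-position because there it is conjugated with ring A.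

Step 5
Reactants: 12 methyl (3Z)-3-[(3,4,5-trimethoxybenzyloxy)methyl]-4-(2,4,5-trimethoxyphenyl)but-3-enoate
Product: 13 methyl (3Z)-2-diazo-3-[(3,4,5-trimethoxybenzyloxy)methyl]-4-(2,4,5-trimethoxyphenyl)but-3-enoate
Conditions: p-ABSA, DBU, MeCN, 0 °C
Reagents that add atoms: 4-acetamidobenzenesulfonyl azide (p-ABSA), CC(=O)Nc1ccc(cc1)S(=O)(=O)N=[N+]=[N-]
Why: Regitz diazo transfer to a β,γ-unsaturated ester; DBU removes a proton from the CH2 that is activated by both the ester and the styrene unit, the carbanion attacks the terminal nitrogen of the sulfonyl azide, and loss of the sulfonamide leaves the vinyl diazo ester. Compound 13 is kept cold and used at once to avoid electrocyclisation to a pyrazole.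

Step 6
Reactants: 13 methyl (3Z)-2-diazo-3-[(3,4,5-trimethoxybenzyloxy)methyl]-4-(2,4,5-trimethoxyphenyl)but-3-enoate
Product: 15 methyl (2R,3S,4Z)-4-(2,4,5-trimethoxybenzylidene)-2-(3,4,5-trimethoxyphenyl)oxolane-3-carboxylate, via rhodium vinylcarbene 14 (not isolated)
Conditions: Rh2(S-PTTL)4 (1 mol%), toluene, −60 → −20 °C, slow addition of 13
Reagents that add atoms: none
Why: Dirhodium tetrakis[N-phthaloyl-(S)-tert-leucinate] takes N2 from 13 and gives the electrophilic donor/acceptor carbene 14, which has no hydrogen on the neighbouring carbon and so cannot undergo a 1,2-shift. The carbene carbon then inserts into one of the two enantiotopic benzylic C–H bonds of the ArCH2–O group five atoms away, through a three-centre transition state with much hydride-transfer character, which forms the C2–C3 bond and releases the catalyst. The closest known reaction type is the enantioselective intramolecular 1,5-C–H insertion of aryl and vinyl diazoacetates into benzylic ether C–H bonds with chiral dirhodium carboxylates, which gives cis-2-aryl oxacycle-3-carboxylates. The oxolane closes by C–C bond formation between the carbene carbon and the ether carbon through a five-membered cyclic transition state (1,5-insertion), the alkene staying exocyclic. C2 and C3 are created together: by analogy with the dihydrobenzofuran cases their cis relationship should be the kinetic outcome of the compact insertion transition state, and the absolute configuration (2R,3S) should come from the chiral pocket of the four phthalimido carboxylate ligands, which selects one enantiotopic hydrogen and one face of the carbene. The step needs 1,5-insertion in preference to cyclopropene formation, to attack on either electron-rich arene and to thermal pyrazole formation. The substrate helps through its Z alkene, which holds ring A on the far side of the double bond from the carbene carbon, through the ether oxygen, which makes the targeted C–H bond the most hydridic one within reach, and through the five-membered geometry, which is favoured over the seven-membered ring that attack on ring B would need; low temperature and slow addition keep 14 from meeting a second molecule of 13.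

Step 7
Reactants: 15 methyl (2R,3S,4Z)-4-(2,4,5-trimethoxybenzylidene)-2-(3,4,5-trimethoxyphenyl)oxolane-3-carboxylate
Product: 16 methyl (2R,3S,4R)-4-(2,4,5-trimethoxybenzyl)-2-(3,4,5-trimethoxyphenyl)oxolane-3-carboxylate
Conditions: H2 (1 atm), 5% Rh/Al2O3, EtOAc, rt
Reagents that add atoms: none
Why: Heterogeneous syn hydrogenation of the exocyclic trisubstituted alkene; the cis aryl and ester groups on C2 and C3 cover one face of the ring, so hydrogen should reach C4 from the other face, which places the new benzyl group cis to both and sets C4 as R. Rh/Al2O3 in a neutral solvent is chosen because it has little tendency to cleave allylic or benzylic C–O bonds or to move the double bond, and a non-coordinating catalyst is preferred to a homogeneous one that the ester could direct to the wrong face.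

Step 8
Reactants: 16 methyl (2R,3S,4R)-4-(2,4,5-trimethoxybenzyl)-2-(3,4,5-trimethoxyphenyl)oxolane-3-carboxylate
Product: 17 [(2R,3R,4R)-4-(2,4,5-trimethoxybenzyl)-2-(3,4,5-trimethoxyphenyl)oxolan-3-yl]methanol
Conditions: LiAlH4, THF, 0 °C; aqueous NaOH work-up
Reagents that add atoms: none
Why: Hydride reduction of the methyl ester to the primary alcohol; at 0 °C reduction should be much faster than enolisation, so C3, which lies α to the carbonyl and β to the ring oxygen, should be neither epimerised nor lost by elimination. The aryl methyl ethers and the oxolane are inert, and the C3 descriptor changes from S to R only because the priorities change.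

## Compound list

1 | 1-iodo-2,4,5-trimethoxybenzene | COc1cc(OC)c(OC)cc1I | starting material
2 | prop-2-yn-1-ol | OCC#C | starting material
3 | 3-(2,4,5-trimethoxyphenyl)prop-2-yn-1-ol | COc1cc(OC)c(OC)cc1C#CCO | intermediate
4 | lithium 3-(2,4,5-trimethoxyphenyl)prop-2-yn-1-olate | COc1cc(OC)c(OC)cc1C#CC[O-].[Li+] | intermediate (not isolated)
5 | lithium (E)-2-[chlorobis(cyclopentadienyl)zirconio]-3-(2,4,5-trimethoxyphenyl)prop-2-en-1-olate (cyclopentadienyl rings drawn as simple C5H5 substituents) | COc1cc(OC)c(OC)cc1/C=C(/[Zr](Cl)(C1C=CC=C1)C1C=CC=C1)C[O-].[Li+] | intermediate (not isolated)
6 | (E)-2-iodo-3-(2,4,5-trimethoxyphenyl)prop-2-en-1-ol | COc1cc(OC)c(OC)cc1/C=C(/I)CO | intermediate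
7 | 5-(chloromethyl)-1,2,3-trimethoxybenzene | COc1cc(CCl)cc(OC)c1OC | starting material
8 | sodium (E)-2-iodo-3-(2,4,5-trimethoxyphenyl)prop-2-en-1-olate | COc1cc(OC)c(OC)cc1/C=C(/I)C[O-].[Na+] | intermediate (not isolated)
9 | (E)-1-[2-iodo-3-(3,4,5-trimethoxybenzyloxy)prop-1-enyl]-2,4,5-trimethoxybenzene | COc1cc(OC)c(OC)cc1/C=C(/I)COCc1cc(OC)c(OC)c(OC)c1 | intermediate
10 | methyl bromoacetate | COC(=O)CBr | starting material
11 | (2-methoxy-2-oxoethyl)zinc bromide (Reformatsky reagent) | COC(=O)C[Zn]Br | intermediate (not isolated)
12 | methyl (3Z)-3-[(3,4,5-trimethoxybenzyloxy)methyl]-4-(2,4,5-trimethoxyphenyl)but-3-enoate | COC(=O)C/C(COCc1cc(OC)c(OC)c(OC)c1)=C/c1cc(OC)c(OC)cc1OC | intermediate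
13 | methyl (3Z)-2-diazo-3-[(3,4,5-trimethoxybenzyloxy)methyl]-4-(2,4,5-trimethoxyphenyl)but-3-enoate | COC(=O)C(=[N+]=[N-])/C(COCc1cc(OC)c(OC)c(OC)c1)=C/c1cc(OC)c(OC)cc1OC | intermediate
14 | rhodium vinylcarbene from 13 (N2 replaced by the Rh2(S-PTTL)4 unit, drawn as [Rh]) | COC(=O)C(=[Rh])/C(COCc1cc(OC)c(OC)c(OC)c1)=C/c1cc(OC)c(OC)cc1OC | intermediate (not isolated)
15 | methyl (2R,3S,4Z)-4-(2,4,5-trimethoxybenzylidene)-2-(3,4,5-trimethoxyphenyl)oxolane-3-carboxylate | COc1cc(OC)c(OC)cc1/C=C1\CO[C@@H](c2cc(OC)c(OC)c(OC)c2)[C@H]1C(=O)OC | intermediate
16 | methyl (2R,3S,4R)-4-(2,4,5-trimethoxybenzyl)-2-(3,4,5-trimethoxyphenyl)oxolane-3-carboxylate | COc1cc(OC)c(OC)cc1C[C@H]1CO[C@@H](c2cc(OC)c(OC)c(OC)c2)[C@H]1C(=O)OC | intermediate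
17 | [(2R,3R,4R)-4-(2,4,5-trimethoxybenzyl)-2-(3,4,5-trimethoxyphenyl)oxolan-3-yl]methanol | COc1cc(OC)c(OC)cc1C[C@H]1CO[C@@H](c2cc(OC)c(OC)c(OC)c2)[C@H]1CO | target

## Step count and risks

Total step count: 8. Longest linear sequence: 8 steps (from 1 to 17).

Least certain steps:

**Step 6 (key step).** The carbene may be diverted: closure onto its own double bond to a cyclopropene, or electrophilic attack on ring B, whose ortho positions are activated by two methoxy groups. It may also insert with poor cis or enantio selectivity, because the vinyl group has to twist out of conjugation in the insertion geometry and the catalyst model is taken from aryl carbenes.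

Fallback: the ring is built without a carbene, setting out from 1 and 2 and rejoining the route at 16.
- Lithium prop-2-yn-1-olate (from 2 and n-BuLi) is combined in THF/DMSO with the Knoevenagel-type acceptor dimethyl 2-(3,4,5-trimethoxybenzylidene)malonate F1, with 1 and with PdCl2(PPh3)2 (cat.). Oxa-Michael addition gives a malonate anion, which attacks the alkyne anti to the arylpalladium iodide formed from 1 (5-exo-dig). Reductive elimination should give racemic dimethyl (4Z)-2-(3,4,5-trimethoxyphenyl)-4-(2,4,5-trimethoxybenzylidene)oxolane-3,3-dicarboxylate F2, with the benzylidene geometry of 15.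
- Krapcho dealkoxycarbonylation (LiCl, wet DMSO, 140 °C) should remove one ester group and, the double bond moving into conjugation with the other, give racemic methyl 4-(2,4,5-trimethoxybenzyl)-2-(3,4,5-trimethoxyphenyl)-2,5-dihydrofuran-3-carboxylate F3.
- Hydrogenation over Rh/Al2O3 from the face opposite the C2 aryl group should give the all-cis ester as a racemate. Chromatography on a chiral stationary phase separates 16 from its enantiomer methyl (2S,3R,4S)-4-(2,4,5-trimethoxybenzyl)-2-(3,4,5-trimethoxyphenyl)oxolane-3-carboxylate F4.
- The price is half the material and a tetrasubstituted alkene to hydrogenate.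

**Step 2.** Regiocontrol of the Zr–H addition may be incomplete: the aryl group could draw part of the zirconium to the benzylic carbon, and the two iodides would be hard to separate.

Fallback: from 3, hydrostannation with Bu3SnH and Mo(CO)3(CNt-Bu)3 (cat.) in THF. This delivers tin syn to the carbon next to the carbinol and should give (E)-2-(tributylstannyl)-3-(2,4,5-trimethoxyphenyl)prop-2-en-1-ol F5, which can be freed of its regioisomer by chromatography. Iododestannylation with I2 in CH2Cl2 at 0 °C goes with retention and returns to the route at 6.

**Step 4.** Transmetalation of the zinc enolate to the hindered, α-branched alkenylpalladium iodide may be slow, which leaves time for β-alkoxide elimination to an allene or for reduction of the C–I bond.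

Fallback: the polarity is reversed. From 9, Miyaura borylation (B2pin2, PdCl2(PPh3)2, KOPh, toluene, 50 °C) should give 2-[(Z)-1-(2,4,5-trimethoxyphenyl)-3-(3,4,5-trimethoxybenzyloxy)prop-1-en-2-yl]-4,4,5,5-tetramethyl-1,3,2-dioxaborolane F6. Suzuki–Miyaura coupling of F6 with 10 (Pd(OAc)2, tri(1-naphthyl)phosphine, K3PO4, THF/H2O) then returns to the route at 12.

**Step 5.** The alkene geometry may be lost, or the double bond may migrate, through the extended enolate that DBU generates; the product may also cyclise to a pyrazole on standing.

Fallback: from 9 directly to 13 by palladium-catalysed coupling of the alkenyl iodide with methyl diazoacetate (Pd(PPh3)4, Et3N, n-Bu4NBr, MeCN, rt). This is a known C–H alkenylation of diazoacetates; it keeps the alkene geometry, never forms the enolate, and passes through no new isolated compound.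

**Step 7.** The allylic C5–O or the benzylic C2–O bond may be cleaved by hydrogenolysis, the double bond may migrate into conjugation with the ester on the metal surface (which erases C3), or the facial bias may be insufficient.

Fallback: the order of the last two operations is changed, setting out from 15 and rejoining at 17.
- Reduction with i-Bu2AlH (CH2Cl2, −78 °C) gives [(2R,3R,4Z)-4-(2,4,5-trimethoxybenzylidene)-2-(3,4,5-trimethoxyphenyl)oxolan-3-yl]methanol F7, which no longer has an epimerisable centre.
- Silylation (TBDPSCl, imidazole, DMF) gives its tert-butyldiphenylsilyl ether F8, whose bulky group enlarges the shielding of the occupied face.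
- Hydrogenation over Rh/Al2O3 gives the saturated all-cis silyl ether F9. Diimide from 2-nitrobenzenesulfonohydrazide and Et3N can be used if hydrogenolysis persists.
- n-Bu4NF in THF releases 17.

## Further compounds

F1 | step 6 | dimethyl 2-(3,4,5-trimethoxybenzylidene)malonate | COC(=O)C(=Cc1cc(OC)c(OC)c(OC)c1)C(=O)OC
F2 | step 6 | dimethyl (4Z)-2-(3,4,5-trimethoxyphenyl)-4-(2,4,5-trimethoxybenzylidene)oxolane-3,3-dicarboxylate (racemic) | COC(=O)C1(C(=O)OC)C(c2cc(OC)c(OC)c(OC)c2)OC/C1=C\c1cc(OC)c(OC)cc1OC
F3 | step 6 | methyl 4-(2,4,5-trimethoxybenzyl)-2-(3,4,5-trimethoxyphenyl)-2,5-dihydrofuran-3-carboxylate (racemic) | COC(=O)C1=C(Cc2cc(OC)c(OC)cc2OC)COC1c1cc(OC)c(OC)c(OC)c1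
F4 | step 6 | methyl (2S,3R,4S)-4-(2,4,5-trimethoxybenzyl)-2-(3,4,5-trimethoxyphenyl)oxolane-3-carboxylate (enantiomer of 16) | COc1cc(OC)c(OC)cc1C[C@@H]1CO[C@H](c2cc(OC)c(OC)c(OC)c2)[C@@H]1C(=O)OC
F5 | step 2 | (E)-2-(tributylstannyl)-3-(2,4,5-trimethoxyphenyl)prop-2-en-1-ol | CCCC[Sn](CCCC)(CCCC)/C(CO)=C/c1cc(OC)c(OC)cc1OC
F6 | step 4 | 2-[(Z)-1-(2,4,5-trimethoxyphenyl)-3-(3,4,5-trimethoxybenzyloxy)prop-1-en-2-yl]-4,4,5,5-tetramethyl-1,3,2-dioxaborolane | COc1cc(OC)c(OC)cc1/C=C(/B1OC(C)(C)C(C)(C)O1)COCc1cc(OC)c(OC)c(OC)c1
F0 | step 5 | none | none
F7 | step 7 | [(2R,3R,4Z)-4-(2,4,5-trimethoxybenzylidene)-2-(3,4,5-trimethoxyphenyl)oxolan-3-yl]methanol | COc1cc(OC)c(OC)cc1/C=C1\CO[C@@H](c2cc(OC)c(OC)c(OC)c2)[C@H]1CO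
F8 | step 7 | tert-butyldiphenylsilyl ether of F7 | COc1cc(OC)c(OC)cc1/C=C1\CO[C@@H](c2cc(OC)c(OC)c(OC)c2)[C@H]1CO[Si](c1ccccc1)(c1ccccc1)C(C)(C)C
F9 | step 7 | tert-butyldiphenylsilyl ether of 17 | COc1cc(OC)c(OC)cc1C[C@H]1CO[C@@H](c2cc(OC)c(OC)c(OC)c2)[C@H]1CO[Si](c1ccccc1)(c1ccccc1)C(C)(C)C
A1 | alternative 1 | 2-(3,4,5-trimethoxyphenyl)furan | COc1cc(cc(OC)c1OC)-c1ccco1
A2 | alternative 1 | maleic anhydride | O=C1OC(=O)C=C1
A3 | alternative 1 | exo 1-(3,4,5-trimethoxyphenyl)-7-oxabicyclo[2.2.1]hept-5-ene-2,3-dicarboxylic anhydride | O=C1OC(=O)[C@@H]2[C@H]1[C@@]1(c3cc(OC)c(OC)c(OC)c3)C=C[C@@H]2O1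
A4 | alternative 2 | 2-(tert-butyldimethylsilyloxymethyl)-3-(3,4,5-trimethoxyphenyl)-2-[3-(2,4,5-trimethoxyphenyl)prop-1-en-2-yl]oxirane, aryl cis to the alkenyl group | C=C(Cc1cc(OC)c(OC)cc1OC)[C@@]1(CO[Si](C)(C)C(C)(C)C)O[C@H]1c1cc(OC)c(OC)c(OC)c1
A5 | alternative 2 | 3-(tert-butyldimethylsilyloxymethyl)-4-(2,4,5-trimethoxybenzyl)-2-(3,4,5-trimethoxyphenyl)-2,5-dihydrofuran, C2 configured as in the target | COc1cc(OC)c(OC)cc1CC1=C(CO[Si](C)(C)C(C)(C)C)[C@H](c2cc(OC)c(OC)c(OC)c2)OC1
A6 | alternative 3 | (R)-2-(2,4,5-trimethoxybenzyl)-4-(3,4,5-trimethoxyphenyl)but-3-yn-1-ol | OC[C@H](Cc1cc(OC)c(OC)cc1OC)C#Cc1cc(OC)c(OC)c(OC)c1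
A7 | alternative 3 | methyl 4-(2,4,5-trimethoxybenzyl)-2-(3,4,5-trimethoxyphenyl)-4,5-dihydrofuran-3-carboxylate, C4 configured as in the target | COc1cc(OC)c(OC)cc1C[C@H]1COC(c2cc(OC)c(OC)c(OC)c2)=C1C(=O)OC
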